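**Retrosynthetic overview**
- Target 11 is traced back, by removal of the two benzyl groups and of the formyl group (Vilsmeier formylation at the ring carbon para to OMe), to the (R)-acetate 9.
- The strategy rests on C2' of the side chain: a CH–OAc carbon lying between the benzylic C1'H2 on the benzene ring and C3'H2 of the undecyl chain, two methylene flanks that a ketone reduction could barely distinguish. It is cut at C2'–C3' and at O–acetyl into arylacetaldehyde 5, acetyl bromide 6 and 1-undecene 7, which are joined by an enantioconvergent nickel hydride coupling.
- Aldehyde 5 comes from o-eugenol 1 by para-oxidation to the quinone, reduction, dibenzylation and oxidative cleavage of the allyl group.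
- No ring is formed; the benzene ring of o-eugenol is the only ring and is carried through.

Key step: step 5

Assumption: the sense of induction of the nickel/bis(oxazoline) catalyst is not derived here; the ligand antipode that delivers the R acetate is used, and the configuration is to be confirmed on 9.

**Step 1**
Reactants: 1 2-allyl-6-methoxyphenol (o-eugenol)
Product: 2 2-allyl-6-methoxy-1,4-benzoquinone
Conditions: (KSO3)2NO (2.2 equiv), KH2PO4, H2O/acetone, 0 °C → rt
Reagents that add atoms: potassium nitrosodisulfonate (Fremy's salt), [K+].[K+].[O]N(S(=O)(=O)[O-])S(=O)(=O)[O-]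
Why: Teuber oxidation, in which the nitroxyl radical removes the phenolic hydrogen and a second equivalent oxygenates the free para carbon, should give the p-quinone and leave the allyl group alone.

**Step 2**
Reactants: 2 2-allyl-6-methoxy-1,4-benzoquinone
Product: 3 2-allyl-6-methoxybenzene-1,4-diol
Conditions: Na2S2O4, EtOAc/H2O, rt; crude product used at once
Reagents that add atoms: none
Why: Dithionite reduction of a quinone to its hydroquinone is a fast two-electron reduction that does not touch the terminal alkene.

**Step 3**
Reactants: 3 2-allyl-6-methoxybenzene-1,4-diol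
Product: 4 1-allyl-2,5-bis(benzyloxy)-3-methoxybenzene
Conditions: BnBr, K2CO3, DMF (degassed), rt → 50 °C
Reagents that add atoms: benzyl bromide, BrCc1ccccc1
Why: Williamson etherification of both phenoxides under carbonate conditions should proceed without isomerising the allyl group, and degassing keeps the hydroquinone from re-oxidising.

**Step 4**
Reactants: 4 1-allyl-2,5-bis(benzyloxy)-3-methoxybenzene
Product: 5 2-[2,5-bis(benzyloxy)-3-methoxyphenyl]acetaldehyde
Conditions: OsO4 (cat.), NaIO4, 2,6-lutidine, dioxane/H2O, rt; used promptly
Reagents that add atoms: osmium tetroxide, O=[Os](=O)(=O)=O; sodium periodate, [Na+].[O-]I(=O)(=O)=O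
Why: Lemieux–Johnson oxidation (catalytic osmylation of the terminal alkene, then periodate cleavage of the diol) should give the arylacetaldehyde without attacking the electron-rich ring, which ozone might.

**Step 5**
Reactants: 5 2-[2,5-bis(benzyloxy)-3-methoxyphenyl]acetaldehyde; 6 acetyl bromide; 7 1-undecene
Product: 9 (R)-1-[2,5-bis(benzyloxy)-3-methoxyphenyl]tridecan-2-yl acetate, via racemic 1-bromoalkyl acetate 8 (not isolated)
Conditions: 6 (1.0 equiv), i-Pr2O, 0 °C → rt, no Lewis acid; then NiBr2·glyme (10 mol %), chiral bis(oxazoline) L* (12 mol %), 7, (EtO)3SiH, K3PO4·H2O, DMA/i-Pr2O, rt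
Reagents that add atoms: none
Why: Acetyl bromide adds across the C=O of 5 to give racemic bromo acetate 8; low-valent nickel abstracts bromine from either enantiomer to give one planar α-acetoxyalkyl radical, while the ligand-bound Ni–H made from the silane inserts 1-undecene in the anti-Markovnikov sense to a primary undecyl–nickel species that captures the radical and reductively eliminates, forming C2'–C3'. The closest known reaction type is the nickel-hydride-catalysed enantioconvergent coupling of racemic α-haloalkyl esters, generated in the flask from an aldehyde and an acyl bromide, with terminal olefins and a hydrosilane. No ring is closed. The C2' stereocentre is set by the chiral bis(oxazoline)–nickel complex, which has to tell OAc from CH2Ar at the radical carbon (not one methylene from another) and can use the acetate carbonyl as a second binding point. The step needs linear hydrometalation, which the unhindered monosubstituted olefin secures, and selectivity for the C–Br bond over the aryl and benzyl ethers, which nickel should not activate at room temperature. Complete conversion of 5 into 8 before the silane is added should prevent hydrosilylation of the aldehyde.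

**Step 6**
Reactants: 9 (R)-1-[2,5-bis(benzyloxy)-3-methoxyphenyl]tridecan-2-yl acetate
Product: 10 (R)-1-[3,6-bis(benzyloxy)-2-formyl-5-methoxyphenyl]tridecan-2-yl acetate
Conditions: POCl3, DMF, 0 → 70 °C; then ice/H2O
Reagents that add atoms: N,N-dimethylformamide, CN(C)C=O; water, O
Why: Vilsmeier–Haack formylation should occur at the ring carbon para to OMe and ortho to the 5-benzyloxy group (C6 of 9), the position that reacts in 1,2,4-trialkoxybenzenes and orcinol ethers, whereas C4 is shielded between OBn and an OMe whose methyl is turned toward it by the neighbouring benzyloxy group.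

**Step 7**
Reactants: 10 (R)-1-[3,6-bis(benzyloxy)-2-formyl-5-methoxyphenyl]tridecan-2-yl acetate
Product: 11 (R)-1-(2-formyl-3,6-dihydroxy-5-methoxyphenyl)tridecan-2-yl acetate
Conditions: BCl3, C6HMe5, CH2Cl2, –78 °C; then H2O, work-up under Ar
Reagents that add atoms: none
Why: Lewis-acid debenzylation of aryl benzyl ethers with pentamethylbenzene as cation scavenger should free both phenols at –78 °C while the secondary acetate, the methyl ether para to the aldehyde and the C2' stereocentre stay intact, and the scavenger keeps benzyl cations off the free ring position.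

**Compound list**
1 | 2-allyl-6-methoxyphenol (o-eugenol) | C=CCc1cccc(OC)c1O | starting material
2 | 2-allyl-6-methoxy-1,4-benzoquinone | C=CCC1=CC(=O)C=C(OC)C1=O | intermediate
3 | 2-allyl-6-methoxybenzene-1,4-diol | C=CCc1cc(O)cc(OC)c1O | intermediate
4 | 1-allyl-2,5-bis(benzyloxy)-3-methoxybenzene | C=CCc1cc(OCc2ccccc2)cc(OC)c1OCc1ccccc1 | intermediate
5 | 2-[2,5-bis(benzyloxy)-3-methoxyphenyl]acetaldehyde | O=CCc1cc(OCc2ccccc2)cc(OC)c1OCc1ccccc1 | intermediate
6 | acetyl bromide | CC(=O)Br | starting material
7 | 1-undecene | C=CCCCCCCCCC | starting material
8 | rac-1-bromo-2-[2,5-bis(benzyloxy)-3-methoxyphenyl]ethyl acetate | CC(=O)OC(Br)Cc1cc(OCc2ccccc2)cc(OC)c1OCc1ccccc1 | intermediate (not isolated)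
9 | (R)-1-[2,5-bis(benzyloxy)-3-methoxyphenyl]tridecan-2-yl acetate | CCCCCCCCCCC[C@H](Cc1cc(OCc2ccccc2)cc(OC)c1OCc1ccccc1)OC(C)=O | intermediate
10 | (R)-1-[3,6-bis(benzyloxy)-2-formyl-5-methoxyphenyl]tridecan-2-yl acetate | CCCCCCCCCCC[C@H](Cc1c(OCc2ccccc2)c(OC)cc(OCc2ccccc2)c1C=O)OC(C)=O | intermediate
11 | (R)-1-(2-formyl-3,6-dihydroxy-5-methoxyphenyl)tridecan-2-yl acetate | CCCCCCCCCCC[C@H](Cc1c(O)c(OC)cc(O)c1C=O)OC(C)=O | target

**Total step count:** 7
**Longest linear sequence:** 7 steps (1 → 11)

**Steps most likely to fail**

Step 5. Bromo acetate 8 may be lost before the radical forms, by elimination of HBr to the styrenyl enol acetate or by attack of the ortho benzyloxy oxygen on the C–Br carbon, and the catalyst may select the faces of the α-acetoxy radical poorly. The fallback sets out from 4 and returns at 9. Epoxidation of 4 (mCPBA, NaHCO3, CH2Cl2) should give racemic 2-[2,5-bis(benzyloxy)-3-methoxybenzyl]oxirane F1. Hydrolytic kinetic resolution (chiral (salen)Co(III)OAc, 0.55 equiv H2O, catalyst antipode chosen to consume the R epoxide) should leave (S)-2-[2,5-bis(benzyloxy)-3-methoxybenzyl]oxirane F2. Copper-catalysed opening at the terminal carbon (decylmagnesium bromide, CuI, THF, –30 °C) should give (R)-1-[2,5-bis(benzyloxy)-3-methoxyphenyl]tridecan-2-ol F3; the stereocentre is not touched, and the descriptor changes from S to R only because the CIP priorities change. Acetylation (Ac2O, pyridine, DMAP) then gives 9.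

Step 6. Electrophilic substitution may stall at the crowded C6 position between the benzyloxy group and the branched side chain, or divert in part to C4. The fallback sets out from 9 and returns at 10. Bromination with NBS (MeCN, 0 °C, dark), a smaller electrophile that is strongly para-directed by OMe, should give (R)-1-[3,6-bis(benzyloxy)-2-bromo-5-methoxyphenyl]tridecan-2-yl acetate F4, whose substitution pattern can be checked before carbon is introduced. Palladium-catalysed reductive carbonylation (CO/H2, Pd(OAc)2, di(1-adamantyl)-n-butylphosphine, TMEDA, toluene, 100 °C) should then replace bromine by the formyl group and give 10.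

Step 7. The Lewis acid may cleave or shift the acetate or demethylate the ether next to the freed phenol, and the hydroquinone may oxidise in air to the quinone during work-up. The fallback sets out from 10 and returns at 11: hydrogenolysis of both benzyl ethers (H2 1 atm, Pd/C, EtOAc, rt, stopped before the aldehyde is reduced) is neutral and reductive and should give 11 directly. This fallback makes no new compound (F0: none).

**Further compounds**
F1 | step 5 | rac-2-[2,5-bis(benzyloxy)-3-methoxybenzyl]oxirane | C1OC1Cc1cc(OCc2ccccc2)cc(OC)c1OCc1ccccc1
F2 | step 5 | (S)-2-[2,5-bis(benzyloxy)-3-methoxybenzyl]oxirane | C1[C@H](Cc2cc(OCc3ccccc3)cc(OC)c2OCc2ccccc2)O1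
F3 | step 5 | (R)-1-[2,5-bis(benzyloxy)-3-methoxyphenyl]tridecan-2-ol | CCCCCCCCCCC[C@H](Cc1cc(OCc2ccccc2)cc(OC)c1OCc1ccccc1)O
F4 | step 6 | (R)-1-[3,6-bis(benzyloxy)-2-bromo-5-methoxyphenyl]tridecan-2-yl acetate | CCCCCCCCCCC[C@H](Cc1c(OCc2ccccc2)c(OC)cc(OCc2ccccc2)c1Br)OC(C)=O
F0 | step 7 | none | none
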